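Late in Saturday's run the target stood at 101 % of the substrate charged, which within the scatter is the full charge. Partner was in excess there, more of it than of substrate, the limiting reagent. So I took that run as a ruler on which each share of the charge has its time.

| flask | substrate | coupling partner | catalyst | time |
|---|---|---|---|---|
| Thursday's | 300 mM | 750 mM | 9.00 mM |  |
| Sunday's | 180 mM | 630 mM | 9.00 mM |  |
| Saturday's | 300 mM | 2200 mM | 9.00 mM |  |
| Monday's | 300 mM | 750 mM | 13.0 mM |  |
| Tuesday's | 300 mM | 750 mM | 27.0 mM | 3.7 h |

| Thursday's run: time / h | Thursday's run: [target] / mM | Sunday's run: time / h | Sunday's run: [target] / mM | Saturday's run: time / h | Saturday's run: [target] / mM | Monday's run: time / h | Monday's run: [target] / mM |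
|---|---|---|---|---|---|---|---|
| 0.13 | 8 | 0.13 | 2 | 0.13 | 22 | 0.13 | 1 |
| 0.40 | 22 | 0.40 | 11 | 0.40 | 55 | 0.40 | 26 |
| 0.77 | 36 | 0.77 | 25 | 0.77 | 112 | 0.77 | 51 |
| 1.2 | 56 | 1.2 | 36 | 1.2 | 175 | 1.2 | 70 |
| 1.7 | 78 | 1.7 | 50 | 1.7 | 231 | 1.7 | 108 |
| 2.3 | 107 | 2.3 | 62 | 2.3 | 272 | 2.3 | 142 |
| 3.0 | 143 | 3.0 | 79 | 3.0 | 291 | 3.0 | 178 |
| 3.7 | 170 | 3.7 | 99 | 3.7 | 302 | 3.7 | 208 |

(each reading ± 3 mM)

- Overall: substrate + coupling partner -> target, with catalyst as catalyst.
- Constant volume, constant temperature.
- The analysis sees a species whether free or bound.
- "The second partner" is coupling partner.
- An order is taken over about fifteen percent of the charge, up and down.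

- how the opening rate goes with [coupling partner] round the charge of the Thursday's run: the exponent of the rate at two percent of substrate gone to target
- how the opening rate goes with [catalyst] round the charge of the Thursday's run: the exponent of the rate at two percent of substrate gone to target
- the Sunday's run starts with 120 mM less of substrate and of coupling partner than the Thursday's run, and with no target. Compared where both hold the same amount of substrate, once fifteen percent of what the Sunday's run was charged with has turned into target, is the Sunday's run faster, slower or alike (within a tenth)?
- target in the Tuesday's run at 3.7 h, as a share of the substrate charged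

I read Saturday's column downward. The share turned was 37.3 % at 0.77 h, 77.0 % at 1.7 h, 90.7 % at 2.3 h and 97.0 % at 3.0 h. Tuesday's run was charged with the same substrate as Saturday's, so at equal share I took the substrate term as the same in both. Catalyst times partner at the start, Tuesday's over Saturday's, is 1.02, so Tuesday's should open on Saturday's line.

I then went round twice. In the first round I took the pace as following catalyst and partner, and I reckoned at the midway share 0.5, where Tuesday's partner has fallen much further in proportion. One Tuesday hour was then worth 0.878 Saturday hours, so 3.7 h became 3.25 h, beyond Saturday's reading at 3.0 h.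

That answer puts much target in Tuesday's flask, so I asked what target does. Thursday's run has used 120 mM, a share 40.0 % of its charge, when it holds what Sunday's run started with. Around there Thursday's climbed at 45.0 mM h⁻¹, while Sunday's early climb was 31.3 mM h⁻¹, slower. I read this as help from target, counting Sunday's early climb as the pace without target: at the catalyst of these two runs, each full share of target adds 1.10 times that pace. I supposed that this help does not grow with catalyst, so it counts for less in Tuesday's run.

Going round again, I put the midway help in. For Tuesday's run this gave 0.670 as clock factor, the Saturday hours that pass in one hour of a flask at equal share. So 3.7 h became 2.48 h, between Saturday's readings at 2.3 h and 3.0 h, and interpolation gave 92.3 %, the share I committed to.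

The forecast gave 1 for the order in partner, 0.75 for the order in catalyst, slower for Sunday's run and 90 % for Tuesday's, a little lower than my share. On Sunday's run it said: “Sunday is therefore slower, which suggests Thursday's accumulated product helps or the catalyst activates over time.”

The simulation gave 1.0, 0.95, slower and 89.9 %.

    catalyst + substrate + coupling partner → target + catalyst (60.48 L² mol⁻² h⁻¹)
    catalyst + substrate ⇌ idle catalyst-substrate complex, settled at all times (6.410 L mol⁻¹)
    substrate + coupling partner + target → 2 target (1.422 L² mol⁻² h⁻¹)

Sunday's gap comes from the target step: with that step taken out, Sunday's pace over Thursday's at equal substrate goes from 0.65 to 1.0. That step needs target and no catalyst, so the clock factor 0.670 discounts Saturday's ruler for it, and Tuesday's 3.7 h reads as 2.48 h there. On Monday's run, reckoned at the share 0.250, midway to the share 0.5, the factor is 0.428, which turns Saturday's 1.01 h to the share 0.5 into 2.36 h, against Monday's 2.44 h.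

The data are calculated from invented constants.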